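The dihydrofuran ring is opened at C2–C3 and at O1–C7a. This returns 3,4,5-trimethoxybenzaldehyde, which supplies O1 and C2, and 2-bromo-3-methoxystyrene, whose vinyl group becomes C3 with its methyl and whose brominated carbon becomes C7a. The key step exploits that C3 is a benzylic methine on C3a, next to the ring carbon C7a that carries the ether oxygen: enantioselective CuH addition to the vinyl group makes C3 a configured nucleophile for the aldehyde, and the resulting alkoxide is arylated at C7a in the same flask. Both stereocentres and the oxygen ring thus arise in one operation; the propenyl group follows by C5–H borylation and Suzuki–Miyaura coupling.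

Key step: step 2

Remark on the chemistry: 2-bromo-3-methoxybenzaldehyde and (E)-1-bromoprop-1-ene are taken as commercial.

Step 1
Reactants: 1 2-bromo-3-methoxybenzaldehyde; 2 methyltriphenylphosphonium bromide
Product: 3 2-bromo-1-ethenyl-3-methoxybenzene
Conditions: 2, KOtBu, THF, 0 °C to rt
Reagents that add atoms: methyltriphenylphosphonium bromide (2), C[P+](c1ccccc1)(c1ccccc1)c1ccccc1.[Br-]
Why: Wittig methylenation of an aryl aldehyde with the non-stabilised ylide is reliable and should leave the aryl bromide and the methyl ether untouched.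

Step 2
Reactants: 3 2-bromo-1-ethenyl-3-methoxybenzene; 4 3,4,5-trimethoxybenzaldehyde
Product: 7 (2R,3R)-7-methoxy-3-methyl-2-(3,4,5-trimethoxyphenyl)-2,3-dihydro-1-benzofuran, via silyl ether 5 (not isolated), via potassium alkoxide 6 (not isolated)
Conditions: Cu(OAc)2 (5 mol%), Ph-BPE (6 mol%, the enantiomer that gives (2R,3R)-7), (MeO)2MeSiH (2.5 equiv), THF, rt, 4 added slowly by syringe pump; then MeOH, volatiles removed; then KOtBu (2 equiv), CuCl (10 mol%), 2,2,6,6-tetramethylheptane-3,5-dione (TMHD, 20 mol%), toluene, 100 °C, same flask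
Reagents that add atoms: 3,4,5-trimethoxybenzaldehyde (4), O=Cc1cc(OC)c(OC)c(OC)c1
Why: Proposed new method: ligated CuH should add across the vinyl group of 3 in the Markovnikov sense to give a benzylic copper species that adds to the carbonyl of 4 with retention at carbon (C2–C3); the silane then turns the copper alkoxide into silyl ether 5 and returns CuH, and after methanol has destroyed residual Si–H, KOtBu frees alkoxide 6, which CuCl/TMHD arylates at the brominated carbon (O1–C7a). The closest known reaction types are the CuH-catalysed enantioselective reductive coupling of vinylarenes with ketones or imines and of 1,3-dienes with aldehydes, joined here to the Ullmann-type intramolecular O-arylation of 2-(2-bromoaryl)ethanols. The furan ring closes in a 5-exo manner by ipso substitution of bromide at the sp2 carbon C7a, which touches neither stereocentre. C3 is set by the chiral bisphosphine, which selects the face of the vinyl group in the hydrocupration, and is carried into the product with retention. C2 is set in the addition to the aldehyde, where the ligand and the copper-bearing C3 centre should act together in a closed four-centre transition state to favour the (1R,2R) alkoxide that gives the trans ring. The step needs hydrocupration of the alkene to outrun 1,2-reduction of the aldehyde, secured by the Ph-BPE ligand and slow addition of 4, and it needs the C–Br bond to survive until the second stage, secured by the mildness of CuH at room temperature and by the two ortho substituents that rule out an aryne under KOtBu.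

Step 3
Reactants: 7 (2R,3R)-7-methoxy-3-methyl-2-(3,4,5-trimethoxyphenyl)-2,3-dihydro-1-benzofuran; 8 bis(pinacolato)diboron
Product: 9 2-[(2R,3R)-7-methoxy-3-methyl-2-(3,4,5-trimethoxyphenyl)-2,3-dihydro-1-benzofuran-5-yl]-4,4,5,5-tetramethyl-1,3,2-dioxaborolane
Conditions: 8 (1.0 equiv), [Ir(OMe)(cod)]2 (2 mol%), dtbpy (4 mol%), THF, 80 °C
Reagents that add atoms: bis(pinacolato)diboron (8), CC1(C)OB(OC1(C)C)B1OC(C)(C)C(C)(C)O1
Why: [Ir(OMe)(cod)]2/dtbpy-catalysed C–H borylation is governed by sterics, and C5–H is the only ring hydrogen without an ortho substituent (C4–H lies beside the ring fusion, C6–H beside the methoxy group, and both hydrogens of the trimethoxyphenyl ring are flanked on each side), so the boryl group should enter at C5 without touching the stereocentres.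

Step 4
Reactants: 9 2-[(2R,3R)-7-methoxy-3-methyl-2-(3,4,5-trimethoxyphenyl)-2,3-dihydro-1-benzofuran-5-yl]-4,4,5,5-tetramethyl-1,3,2-dioxaborolane; 10 (E)-1-bromoprop-1-ene
Product: 11 (2R,3R)-7-methoxy-3-methyl-5-[(1E)-prop-1-en-1-yl]-2-(3,4,5-trimethoxyphenyl)-2,3-dihydro-1-benzofuran (target)
Conditions: 10 (3 equiv), Pd(dppf)Cl2 (5 mol%), K2CO3 (3 equiv), 1,4-dioxane/H2O, 70 °C, sealed tube
Reagents that add atoms: (E)-1-bromoprop-1-ene (10), C/C=C/Br
Why: Suzuki–Miyaura coupling of an aryl boronate with an alkenyl bromide proceeds with retention of the (E) geometry and should tolerate the benzylic ether and both stereocentres.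

Compound list
1 | 2-bromo-3-methoxybenzaldehyde | O=Cc1cccc(OC)c1Br | starting material
2 | methyltriphenylphosphonium bromide | C[P+](c1ccccc1)(c1ccccc1)c1ccccc1.[Br-] | starting material
3 | 2-bromo-1-ethenyl-3-methoxybenzene | C=Cc1cccc(OC)c1Br | intermediate
4 | 3,4,5-trimethoxybenzaldehyde | O=Cc1cc(OC)c(OC)c(OC)c1 | starting material
5 | [(1R,2R)-2-(2-bromo-3-methoxyphenyl)-1-(3,4,5-trimethoxyphenyl)propoxy]dimethoxy(methyl)silane | C[C@H](c1cccc(OC)c1Br)[C@@H](O[Si](C)(OC)OC)c1cc(OC)c(OC)c(OC)c1 | intermediate (not isolated)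
6 | potassium (1R,2R)-2-(2-bromo-3-methoxyphenyl)-1-(3,4,5-trimethoxyphenyl)propan-1-olate | C[C@H](c1cccc(OC)c1Br)[C@@H]([O-])c1cc(OC)c(OC)c(OC)c1.[K+] | intermediate (not isolated)
7 | (2R,3R)-7-methoxy-3-methyl-2-(3,4,5-trimethoxyphenyl)-2,3-dihydro-1-benzofuran | c1cc(OC)c2c(c1)[C@@H](C)[C@H](c1cc(OC)c(OC)c(OC)c1)O2 | intermediate
8 | bis(pinacolato)diboron | CC1(C)OB(OC1(C)C)B1OC(C)(C)C(C)(C)O1 | starting material
9 | 2-[(2R,3R)-7-methoxy-3-methyl-2-(3,4,5-trimethoxyphenyl)-2,3-dihydro-1-benzofuran-5-yl]-4,4,5,5-tetramethyl-1,3,2-dioxaborolane | CC1(C)OB(OC1(C)C)c1cc(OC)c2c(c1)[C@@H](C)[C@H](c1cc(OC)c(OC)c(OC)c1)O2 | intermediate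
10 | (E)-1-bromoprop-1-ene | C/C=C/Br | starting material
11 | (2R,3R)-7-methoxy-3-methyl-5-[(1E)-prop-1-en-1-yl]-2-(3,4,5-trimethoxyphenyl)-2,3-dihydro-1-benzofuran | C/C=C/c1cc(OC)c2c(c1)[C@@H](C)[C@H](c1cc(OC)c(OC)c(OC)c1)O2 | target

Total step count: 4
Longest linear sequence: 4 steps (1 → 3 → 7 → 9 → 11)

Steps most likely to fail

Step 2. The aldehyde may be reduced by CuH before the alkene is hydrocuprated, the addition to the aldehyde may show poor facial selectivity at C2, and the aryl bromide may be reduced during ring closure. The fallback uses known chemistry, sets out from 3 and comes back at 7. Markovnikov hydroboration of 3 with pinacolborane (CuCl, NaOtBu, DTBM-SEGPHOS antipode chosen for (R), THF) would give 2-[(1R)-1-(2-bromo-3-methoxyphenyl)ethyl]-4,4,5,5-tetramethyl-1,3,2-dioxaborolane F1. KHF2 in MeOH/H2O would convert it into potassium [(1R)-1-(2-bromo-3-methoxyphenyl)ethyl]trifluoroborate F2. Its [RhCl(cod)]2-catalysed 1,2-addition to 4 in dioxane/H2O at 80 °C, a reaction type that keeps the configuration of the benzylic carbon, would give (2R)-2-(2-bromo-3-methoxyphenyl)-1-(3,4,5-trimethoxyphenyl)propan-1-ol F3 as a mixture of epimers at the carbinol carbon. O-Arylation (CuCl, TMHD, KOtBu, toluene, 100 °C) would close the ring to 7 together with its cis isomer (2S,3R)-7-methoxy-3-methyl-2-(3,4,5-trimethoxyphenyl)-2,3-dihydro-1-benzofuran F4. BF3·OEt2 in CH2Cl2 would then equilibrate C2 through the ring-opened benzylic cation towards the trans compound 7.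

Step 3. Borylation may stray to C6 beside the methoxy group or to C4, or the electron-rich ring may react slowly. The fallback sets out from 7 and comes back at 11. C–H thianthrenation (thianthrene S-oxide, trifluoroacetic anhydride, HBF4·OEt2, MeCN, 0 °C) should occur at C5, which is para to O1 and unhindered, to give 5-[(2R,3R)-7-methoxy-3-methyl-2-(3,4,5-trimethoxyphenyl)-2,3-dihydro-1-benzofuran-5-yl]thianthren-5-ium tetrafluoroborate F5. Suzuki–Miyaura coupling of this salt with (E)-prop-1-enylboronic acid pinacol ester (Pd(dppf)Cl2, K3PO4, dioxane/H2O) would give 11 directly.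

Step 4. The volatile bromoalkene may be lost, the electron-rich aryl boronate may protodeboronate, or the alkene geometry may erode. The fallback sets out from 9 and comes back at 11. Coupling of 9 with allyl bromide (Pd(PPh3)4, K2CO3, THF/H2O, 60 °C) would give (2R,3R)-7-methoxy-3-methyl-5-(prop-2-en-1-yl)-2-(3,4,5-trimethoxyphenyl)-2,3-dihydro-1-benzofuran F6. Isomerisation of the allyl group into conjugation (RuHCl(CO)(PPh3)3, toluene, 80 °C) would give the thermodynamically favoured (E)-propenyl compound 11.

Further compounds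
F1 | step 2 | 2-[(1R)-1-(2-bromo-3-methoxyphenyl)ethyl]-4,4,5,5-tetramethyl-1,3,2-dioxaborolane | C[C@H](c1cccc(OC)c1Br)B1OC(C)(C)C(C)(C)O1
F2 | step 2 | potassium [(1R)-1-(2-bromo-3-methoxyphenyl)ethyl]trifluoroborate | C[C@H](c1cccc(OC)c1Br)[B-](F)(F)F.[K+]
F3 | step 2 | (2R)-2-(2-bromo-3-methoxyphenyl)-1-(3,4,5-trimethoxyphenyl)propan-1-ol, mixture of epimers at C1 | C[C@H](c1cccc(OC)c1Br)C(O)c1cc(OC)c(OC)c(OC)c1
F4 | step 2 | (2S,3R)-7-methoxy-3-methyl-2-(3,4,5-trimethoxyphenyl)-2,3-dihydro-1-benzofuran | c1cc(OC)c2c(c1)[C@@H](C)[C@@H](c1cc(OC)c(OC)c(OC)c1)O2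
F5 | step 3 | 5-[(2R,3R)-7-methoxy-3-methyl-2-(3,4,5-trimethoxyphenyl)-2,3-dihydro-1-benzofuran-5-yl]thianthren-5-ium tetrafluoroborate | c1ccc2c(c1)Sc1ccccc1[S+]2c1cc(OC)c2c(c1)[C@@H](C)[C@H](c1cc(OC)c(OC)c(OC)c1)O2.F[B-](F)(F)F
F6 | step 4 | (2R,3R)-7-methoxy-3-methyl-5-(prop-2-en-1-yl)-2-(3,4,5-trimethoxyphenyl)-2,3-dihydro-1-benzofuran | C=CCc1cc(OC)c2c(c1)[C@@H](C)[C@H](c1cc(OC)c(OC)c(OC)c1)O2
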